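(The numbers of this flask are those of an exercise.)

At the full charge of starting material, intermediate A goes 5.17 times as fast into side product by step 5 as on to intermediate B by step 4; I call this ratio the turnover count.

    starting material + coupling partner → intermediate A (k1 = 0.00289 /M/min)
    intermediate B ⇌ intermediate C (K2 = 0.497, k2 = 1.72 × 10⁻⁴ /min)
    starting material + coupling partner → target (k3 = 9.49 × 10⁻⁴ /M/min)
    intermediate A → intermediate B (k4 = 1.45 × 10⁻⁴ /min)
    starting material + intermediate A → side product (k5 = 0.00500 /M/min)

| setting | cedar | birch | ash | larch |
|---|---|---|---|---|
| starting material | 0.15 M | 0.15 M | 0.15 M (fed, over 12 d) | 0.15 M |
| coupling partner | 2.00 equiv | 2.00 equiv (fed, over 12 d) | 2.00 equiv | 2.00 equiv (in portions, 4, over 12 d) |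
| time | 20 d | 20 d | 20 d | 20 d |
| remark | everything together at the start | all else is in the flask from the start; the feed brings no volume worth counting | all else is in the flask from the start; the feed brings no volume worth counting | first portion at the start, last at 12 d |

- which flask leads in amount of side product, in percent of the starting material charged ("all alike" within 1.5 percentage points) (cedar / birch / ash / larch / all alike)
- how much side product is there at the end, in percent of the starting material charged: cedar
- how much side product is there at the end, in percent of the starting material charged: birch
- how much side product is there at the end, in percent of the starting material charged: ash
- how much side product is there at the end, in percent of the starting material charged: larch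

I start with the main path. Steps 1 and 4 turn starting material into intermediate A and then intermediate B, and step 2 shares that between intermediates B and C, so no side product forms. Then I add step 3: for each intermediate A made, the same two reactants make 0.328 of target. Then I add step 5. With a fraction f of the charge present, the count becomes the turnover count times f, and intermediate A enters side product with the share count over one plus count, taking a further starting material with it. At the full charge that share is 83.8%.

In birch the feed lasts 10 lifetimes of coupling partner against everything charged, and the half-life of intermediate A by step 4, 3.32 d, is shorter than the feed. So I hold intermediate A at balance (its steady state) and, in my sum, let f run from the whole charge down to zero. Summing the shares gives 64.0% side product. Larch receives the same partner over the same time in portions, so my sum gives it the same figure.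

In ash the feed lasts 20 lifetimes of starting material against everything charged, so I take f near 0.0502. The count falls to 0.260, and the same shares give 26.9%.

In cedar the half-life of starting material by step 1, with the coupling partner as charged, 0.56 d, is shorter than that of intermediate A by step 4, so I assume no balance and give no figure. I place cedar between ash and birch.

The forecast names birch as leader, with cedar 34%, birch 62%, ash 24.5% and larch 58%. Its grounds are that side product is worst “when the coupling partner is starved against a full charge of starting material”. It separates birch from larch, which my sum does not, and its ash lies below mine.

| Flask | My reckoning | Simulation |
|---|---|---|
| cedar | none | 33.6% |
| birch | 64.0% | 53.4% |
| ash | 26.9% | 22.6% |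
| larch | 64.0% | 54.9% |

The simulation puts larch first, 1.5 percentage points ahead of birch.

Larch reaches 0.858 of my sum. The neighbouring flask is larch with 0.26 M of starting material, the equivalents and time held. Its turnover count is 8.97, and the same sum gives 70.5%. Scaled by the ratio from larch, that becomes 60.5%. The simulation of that neighbouring flask gives 62.1% side product.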